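A small charge of G meets a charge of J 50.0 times larger in three vessels, and I want the L each one yields.

    J → L (k1 = 0.085 s⁻¹)
    J → Q (k2 = 0.044 s⁻¹)
    J + G → J.G (k3 = 4400 L mol⁻¹ s⁻¹)

| flask | J | G | remark | time |
|---|---|---|---|---|
| west | 0.50 mM | 0.0100 mM | one stirred flow tank at steady state, fed with the mixture as stated, mean residence time 40 s |  |
| north-west | 0.50 mM | 0.0100 mM | a closed flask charged with all of it at once and left for 40 s | 40 s |
| south-west | 0.50 mM (fed, over 32.0 s) | 0.0100 mM | a stirred flask in which J is dosed at a steady rate over 32.0 s without added volume, worked up at 40 s | 40 s |

- the set-up with the highest amount of L at the outlet or at the end, in percent of the J put in ("none" if the first two lie within 2 percentage points) (west / north-west / south-west / none)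
- amount of L at the outlet or at the end, in percent of the J put in, west
- amount of L at the outlet or at the end, in percent of the J put in, north-west
- amount of L at the outlet or at the end, in percent of the J put in, south-west

- the stated concentrations are those of everything mixed, before any reaction; amounts are the same in each set-up
- the feed brings no volume worth counting
- run time (north-west): 40 s

In the closed north-west flask a G lives about 0.455 s at the starting J, far shorter than the 7.75 s a J lives under the steps to L and Q. G is the limiting reagent of its step, so I let it bind 2.00 % of the J at once. After that both remaining steps are first order in J, and they send 65.9 % of the J that reacts to L. The ceiling for L is therefore 64.6 % of the charge.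

What remains is how much J has reacted. The givens fold into 5.16: this is the Damköhler number, the time given counted in lifetimes of J. In north-west the reacted part is one minus exp(−number), which gives 64.2 % L. In the west tank it is number/(1 + number), which, with the same toll to G, gives 54.1 % L.

One number is not enough for the dosed south-west flask, so I split it at the end of the feed into 4.13 lifetimes of feeding and a tail of 1.03. The feed leaves (1 − exp(−feeding))/feeding of the charge as J, and the tail thins that to 8.49 %. Taking that and the toll to G from the charge, I get 59.0 % L. My choice is north-west, ahead of the other two.

The forecast says 54.2 % for west, 64.2 % for north-west and 59 % for south-west, with north-west best, holding that G “simply removes about 2% of the charge in every set-up”.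

The simulation gives 54.2 % for west, 64.2 % for north-west and 59.0 % for south-west, with north-west best.

Now I keep the south-west recipe and read it at 2.5 min. The tail grows from 1.03 to 15.2 lifetimes of J, so the reckoning leaves hardly any of the charge as J and puts L at the ceiling of 64.6 %. That neighbouring flask reads 0 % J, 33.4 % Q and 64.6 % L.

(The constants stand for no real mixture, and the outcome is calculated.)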